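**Retrosynthetic overview**
- The target comes from its 5-O-methyl, 4'-O-MOM ether: the last step frees both phenols (chelation-directed cleavage of the 5-OMe group, acid removal of the MOM group).
- Ring C is the only ring built. It is closed by forming the O1–C2 bond in an enantioselective 6-endo oxa-Michael addition of a 2'-hydroxychalcone, which sets C2 as (S).
- The chalcone comes from a prenylated 2'-hydroxy-4',5',6'-trimethoxyacetophenone and 4-(methoxymethoxy)benzaldehyde by Claisen–Schmidt condensation.
- The prenyl group is put on the one free carbon of ring A by iodination and Stille coupling of the purchased acetophenone. Rings A and B are bought.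

Assumption: the acetophenone, the prenylstannane and the MOM-protected aldehyde are bought as catalog chemicals, and the tert-leucine-derived step 4 catalyst is used as whichever antipode a first run shows to give (2S).

**Step 1**
Reactants: 1 1-(6-hydroxy-2,3,4-trimethoxyphenyl)ethan-1-one (2'-hydroxy-4',5',6'-trimethoxyacetophenone)
Product: 2 1-(2-hydroxy-3-iodo-4,5,6-trimethoxyphenyl)ethan-1-one
Conditions: NIS (1.05 equiv), TsOH·H2O (10 mol%), MeCN, 0 °C → rt
Reagents that add atoms: N-iodosuccinimide, O=C1CCC(=O)N1I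
Why: Electrophilic aromatic iodination (SEAr) at the only unsubstituted ring carbon, which is ortho to the phenol and flanked by a methoxy group, so it outruns α-iodination of the ketone; no stereocenter is formed.

**Step 2**
Reactants: 2 1-(2-hydroxy-3-iodo-4,5,6-trimethoxyphenyl)ethan-1-one; 3 tributyl(3-methylbut-2-en-1-yl)stannane
Product: 4 1-[2-hydroxy-4,5,6-trimethoxy-3-(3-methylbut-2-en-1-yl)phenyl]ethan-1-one
Conditions: Pd(PPh3)4 (5 mol%), DMF, 90 °C
Reagents that add atoms: none
Why: Migita–Kosugi–Stille coupling: zerovalent palladium inserts into the aryl–iodine bond, the allylic stannane transmetalates and reductive elimination at the unhindered CH2 terminus gives the linear prenyl arene under neutral conditions that tolerate the free phenol and the methyl ketone; no stereocenter is formed.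

**Step 3**
Reactants: 4 1-[2-hydroxy-4,5,6-trimethoxy-3-(3-methylbut-2-en-1-yl)phenyl]ethan-1-one; 5 4-(methoxymethoxy)benzaldehyde
Product: 6 (2E)-1-[2-hydroxy-4,5,6-trimethoxy-3-(3-methylbut-2-en-1-yl)phenyl]-3-[4-(methoxymethoxy)phenyl]prop-2-en-1-one
Conditions: KOH (50% aq., 10 equiv), EtOH, 0 °C → rt, 36 h; then AcOH
Reagents that add atoms: none
Why: Claisen–Schmidt (crossed aldol) condensation of the methyl ketone and a non-enolizable aldehyde, followed by E1cB dehydration to the (E)-enone; in excess KOH the chalcone rests as its 2'-phenoxide, which does not ring-close, and the MOM acetal is inert to base.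

**Step 4**
Reactants: 6 (2E)-1-[2-hydroxy-4,5,6-trimethoxy-3-(3-methylbut-2-en-1-yl)phenyl]-3-[4-(methoxymethoxy)phenyl]prop-2-en-1-one
Product: 7 (2S)-5,6,7-trimethoxy-2-[4-(methoxymethoxy)phenyl]-8-(3-methylbut-2-en-1-yl)-2,3-dihydro-4H-chromen-4-one
Conditions: 1-[3,5-bis(trifluoromethyl)phenyl]-3-[3,3-dimethyl-1-{[tris(4-methoxyphenyl)-λ5-phosphanylidene]amino}butan-2-yl]thiourea (10 mol%; its enantiomer chosen for the (2S)-flavanone), toluene, −20 °C, 24 h; then AcOH (20 mol%)
Reagents that add atoms: none
Why: Proposed new method: enantioselective 6-endo-trig intramolecular oxa-Michael addition of an unactivated 2'-hydroxy-6'-methoxychalcone under bifunctional iminophosphorane–thiourea catalysis, forming the O1–C2 bond and setting C2. The P=N superbase deprotonates the 2'-OH to a tight chiral iminophosphonium phenoxide ion pair while the two thiourea N–H bonds bind the enone carbonyl; the 2',6'-disubstitution twists the aroyl group out of the ring plane so the phenoxide sits over C-β; the tert-butyl group of the catalyst is meant to leave only the Si face of C-β open, which gives (2S) after the iminophosphonium N–H protonates the enolate. Low temperature, a non-polar aprotic solvent and the AcOH quench keep the closure under kinetic control against retro-oxa-Michael erosion. The closest known reaction types are the cinchona–thiourea oxa-Michael closure of chalcones activated by an α-ester group and the iminophosphorane-catalysed oxa-Michael addition of alcohols to unsaturated esters and amides.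

**Step 5**
Reactants: 7 (2S)-5,6,7-trimethoxy-2-[4-(methoxymethoxy)phenyl]-8-(3-methylbut-2-en-1-yl)-2,3-dihydro-4H-chromen-4-one
Product: 9 (2S)-5-hydroxy-2-(4-hydroxyphenyl)-6,7-dimethoxy-8-(3-methylbut-2-en-1-yl)-2,3-dihydro-4H-chromen-4-one, via 5-hydroxy MOM ether 8 (not isolated)
Conditions: MgI2·OEt2 (3 equiv), THF, 55 °C; then MeOH, 3 M aq. HCl, 40 °C
Reagents that add atoms: none
Why: Chelation-directed SN2 O-demethylation: magnesium bridges the C4 carbonyl and O5, so iodide attacks only the peri methyl group (this reagent is established for 5-methoxy-8-prenylflavanones and leaves the prenyl alkene and the other methyl ethers alone), then acid-catalysed acetal methanolysis removes the MOM group; neither stage is basic, so C2 is not scrambled through ring opening.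

**Compound list**
1 | 1-(6-hydroxy-2,3,4-trimethoxyphenyl)ethan-1-one | CC(=O)c1c(O)cc(OC)c(OC)c1OC | starting material
2 | 1-(2-hydroxy-3-iodo-4,5,6-trimethoxyphenyl)ethan-1-one | CC(=O)c1c(O)c(I)c(OC)c(OC)c1OC | intermediate
3 | tributyl(3-methylbut-2-en-1-yl)stannane | CCCC[Sn](CCCC)(CCCC)CC=C(C)C | starting material
4 | 1-[2-hydroxy-4,5,6-trimethoxy-3-(3-methylbut-2-en-1-yl)phenyl]ethan-1-one | CC(=O)c1c(O)c(CC=C(C)C)c(OC)c(OC)c1OC | intermediate
5 | 4-(methoxymethoxy)benzaldehyde | O=Cc1ccc(OCOC)cc1 | starting material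
6 | (2E)-1-[2-hydroxy-4,5,6-trimethoxy-3-(3-methylbut-2-en-1-yl)phenyl]-3-[4-(methoxymethoxy)phenyl]prop-2-en-1-one | COc1c(OC)c(OC)c(CC=C(C)C)c(O)c1C(=O)/C=C/c1ccc(OCOC)cc1 | intermediate
7 | (2S)-5,6,7-trimethoxy-2-[4-(methoxymethoxy)phenyl]-8-(3-methylbut-2-en-1-yl)-2,3-dihydro-4H-chromen-4-one | COc1c(OC)c2c(c(CC=C(C)C)c1OC)O[C@H](c1ccc(OCOC)cc1)CC2=O | intermediate
8 | (2S)-5-hydroxy-6,7-dimethoxy-2-[4-(methoxymethoxy)phenyl]-8-(3-methylbut-2-en-1-yl)-2,3-dihydro-4H-chromen-4-one (held in the flask as its magnesium phenoxide, drawn as the phenol) | COc1c(O)c2c(c(CC=C(C)C)c1OC)O[C@H](c1ccc(OCOC)cc1)CC2=O | intermediate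
9 | (2S)-5-hydroxy-2-(4-hydroxyphenyl)-6,7-dimethoxy-8-(3-methylbut-2-en-1-yl)-2,3-dihydro-4H-chromen-4-one (CNP0104932.1) | COc1c(O)c2c(c(CC=C(C)C)c1OC)O[C@H](c1ccc(O)cc1)CC2=O | target

**Step count and risks**
Total step count: 5. Longest linear sequence: 5 steps (1 → 2 → 4 → 6 → 7 → 9).

The three steps most likely to fail:

Step 4, the new ring closure. The risks are low ee or erosion by reversible ring opening; ee and sense are read by chiral HPLC and by the CD spectrum against natural (2S)-flavanones. The known-chemistry fallback sets out from 6 and comes back at 7. Chalcone 6 is closed thermally (NaOAc, EtOH, reflux) to racemic 5,6,7-trimethoxy-2-[4-(methoxymethoxy)phenyl]-8-(3-methylbut-2-en-1-yl)-2,3-dihydro-4H-chromen-4-one F1. Preparative chiral SFC on an amylose tris(3,5-dimethylphenylcarbamate) phase then separates it into 7 and (2R)-5,6,7-trimethoxy-2-[4-(methoxymethoxy)phenyl]-8-(3-methylbut-2-en-1-yl)-2,3-dihydro-4H-chromen-4-one F2. F2 is recycled, since KOH in EtOH opens it back to chalcone 6.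

Step 2, the Stille prenylation. The risks are a sluggish reaction at the doubly flanked iodide and some branched 1,1-dimethylallyl isomer. The fallback sets out from 1 and comes back at 4 without any cross-coupling. O-Allylation of 1 (allyl bromide, K2CO3, DMF, 60 °C) gives 1-[2,3,4-trimethoxy-6-(prop-2-en-1-yloxy)phenyl]ethan-1-one F3. Aromatic Claisen rearrangement (N,N-diethylaniline, 190 °C) moves the allyl group to the only free ortho carbon and gives 1-[2-hydroxy-4,5,6-trimethoxy-3-(prop-2-en-1-yl)phenyl]ethan-1-one F4. Cross-metathesis of F4 in excess 2-methylbut-2-ene (second-generation Grubbs catalyst RuCl2(H2IMes)(PCy3)(=CHPh), CH2Cl2, 40 °C) gives 4.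

Step 5, the double deprotection. The risks are over-demethylation at O6, damage to the prenyl group in the acid stage, or partial loss of ee. The fallback sets out from 2 and comes back at 9; it puts the prenyl group on last so that a stronger Lewis acid can be used. Iodide 2 is condensed with 5 (KOH, EtOH) to (2E)-1-(2-hydroxy-3-iodo-4,5,6-trimethoxyphenyl)-3-[4-(methoxymethoxy)phenyl]prop-2-en-1-one F5. Ring C is closed by the method of step 4, or by its fallback, to (2S)-8-iodo-5,6,7-trimethoxy-2-[4-(methoxymethoxy)phenyl]-2,3-dihydro-4H-chromen-4-one F6. BCl3 (CH2Cl2, −78 → 0 °C) then cleaves the MOM ether and the chelated 5-OMe group in one operation to give (2S)-5-hydroxy-2-(4-hydroxyphenyl)-8-iodo-6,7-dimethoxy-2,3-dihydro-4H-chromen-4-one F7. Stille coupling of F7 and 3 (Pd(PPh3)4, DMF, 80 °C) gives 9.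

**Further compounds**
F1 | step 4 | racemic 5,6,7-trimethoxy-2-[4-(methoxymethoxy)phenyl]-8-(3-methylbut-2-en-1-yl)-2,3-dihydro-4H-chromen-4-one | COc1c(OC)c2c(c(CC=C(C)C)c1OC)OC(c1ccc(OCOC)cc1)CC2=O
F2 | step 4 | (2R)-5,6,7-trimethoxy-2-[4-(methoxymethoxy)phenyl]-8-(3-methylbut-2-en-1-yl)-2,3-dihydro-4H-chromen-4-one | COc1c(OC)c2c(c(CC=C(C)C)c1OC)O[C@@H](c1ccc(OCOC)cc1)CC2=O
F3 | step 2 | 1-[2,3,4-trimethoxy-6-(prop-2-en-1-yloxy)phenyl]ethan-1-one | CC(=O)c1c(OCC=C)cc(OC)c(OC)c1OC
F4 | step 2 | 1-[2-hydroxy-4,5,6-trimethoxy-3-(prop-2-en-1-yl)phenyl]ethan-1-one | CC(=O)c1c(O)c(CC=C)c(OC)c(OC)c1OC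
F5 | step 5 | (2E)-1-(2-hydroxy-3-iodo-4,5,6-trimethoxyphenyl)-3-[4-(methoxymethoxy)phenyl]prop-2-en-1-one | COc1c(OC)c(OC)c(I)c(O)c1C(=O)/C=C/c1ccc(OCOC)cc1
F6 | step 5 | (2S)-8-iodo-5,6,7-trimethoxy-2-[4-(methoxymethoxy)phenyl]-2,3-dihydro-4H-chromen-4-one | COc1c(OC)c2c(c(I)c1OC)O[C@H](c1ccc(OCOC)cc1)CC2=O
F7 | step 5 | (2S)-5-hydroxy-2-(4-hydroxyphenyl)-8-iodo-6,7-dimethoxy-2,3-dihydro-4H-chromen-4-one | COc1c(O)c2c(c(I)c1OC)O[C@H](c1ccc(O)cc1)CC2=O
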